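The route rests on detaching the pyranone ring C from ring A at both fusion bonds, O1–C8a and C4–C4a. In one operation a fluoride-generated 3,5-bis(methoxymethoxy)benzyne is annulated with an (S)-β-hydroxy ester that already holds ring B, the C2 stereocentre, C3 and C4: the hydroxyl adds to the aryne and the aryl anion acylates itself on the ester. The step exploits the ortho relationship of O1 and the C4 acyl group on ring A, and the C5 oxygen, which steers the aryne regiochemistry. The precursors are an ortho-silylaryl triflate from phloroglucinol and a hydroxy ester made by asymmetric transfer hydrogenation.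

Key step: step 7

Remark on the chemistry: the target is the (2S)-flavanone. Flavanone numbering is used throughout (O1, C2, C3, C4, C4a, C5 to C8, C8a; ring A = benzo ring, ring B = 2-aryl group, ring C = pyranone). The carbinol carbon of hydroxy ester 5 keeps the descriptor (S) when it becomes C2, because the priority order O > aryl > CH2 > H does not change. Tributyl(3-methylbut-2-en-1-yl)stannane is taken as commercially available.

**Step 1**
Reactants: 1 bromo ketone 1-(3-bromo-4-methoxyphenyl)ethan-1-one; 2 tributyl(3-methylbut-2-en-1-yl)stannane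
Product: 3 prenyl ketone 1-[4-methoxy-3-(3-methylbut-2-en-1-yl)phenyl]ethan-1-one
Conditions: 2 (1.2 equiv), Pd(PPh3)4 (5 mol%), DMF, 95 °C
Reagents that add atoms: none
Why: Stille coupling of an aryl bromide activated by the para acetyl group; the allyl group passes through a π-allylpalladium intermediate and reductive elimination at its unsubstituted terminus should give the linear prenyl arene.

**Step 2**
Reactants: 3 prenyl ketone 1-[4-methoxy-3-(3-methylbut-2-en-1-yl)phenyl]ethan-1-one
Product: 4 keto ester methyl 3-[4-methoxy-3-(3-methylbut-2-en-1-yl)phenyl]-3-oxopropanoate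
Conditions: NaH (2.5 equiv), (MeO)2CO (3 equiv), THF, reflux; then aq. HCl, 0 °C
Reagents that add atoms: dimethyl carbonate COC(=O)OC
Why: Crossed Claisen condensation in which the methyl ketone enolate is acylated by dimethyl carbonate and the product is drawn out of the equilibrium as its stabilised sodium enolate.

**Step 3**
Reactants: 4 keto ester methyl 3-[4-methoxy-3-(3-methylbut-2-en-1-yl)phenyl]-3-oxopropanoate
Product: 5 hydroxy ester methyl (3S)-3-hydroxy-3-[4-methoxy-3-(3-methylbut-2-en-1-yl)phenyl]propanoate
Conditions: RuCl(p-cymene)[(S,S)-TsDPEN] (1 mol%), HCO2H/Et3N (5:2), 35 °C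
Reagents that add atoms: none
Why: Noyori–Ikariya asymmetric transfer hydrogenation of an aryl ketone, in which the (S,S)-diamine catalyst should deliver hydride to the Re face through the CH/π-organised six-membered transition state and so set the (S) carbinol (the later C2), while the isolated trisubstituted alkene and the ester are not reduced.

**Step 4**
Reactants: 6 benzene-1,3,5-triol (phloroglucinol)
Product: 7 bis-MOM phenol 3,5-bis(methoxymethoxy)phenol
Conditions: MOMCl (2.0 equiv), i-Pr2NEt (2.4 equiv), DMF/CH2Cl2, 0 °C to rt; chromatographic separation from mono- and tris-ethers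
Reagents that add atoms: chloromethyl methyl ether COCCl
Why: O-alkylation of three equivalent hydroxyls is statistical, so two equivalents of MOMCl should make the bis-ether the main component, which is separated by chromatography.

**Step 5**
Reactants: 7 bis-MOM phenol 3,5-bis(methoxymethoxy)phenol
Product: 8 bromophenol 2-bromo-3,5-bis(methoxymethoxy)phenol
Conditions: NBS (1.0 equiv), CH2Cl2, −78 °C
Reagents that add atoms: N-bromosuccinimide O=C1CCC(=O)N1Br
Why: Electrophilic aromatic bromination of a strongly activated phenol, in which the two equivalent positions ortho to the free hydroxyl should react in preference to the more hindered position between the two MOM ethers, and one equivalent of NBS at low temperature should limit dibromination.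

**Step 6**
Reactants: 8 bromophenol 2-bromo-3,5-bis(methoxymethoxy)phenol
Product: 11 silylaryl triflate 3,5-bis(methoxymethoxy)-2-(trimethylsilyl)phenyl trifluoromethanesulfonate, via aryl trimethylsilyl ether 9 (not isolated), via lithium 2-(trimethylsilyl)phenolate 10 (not isolated)
Conditions: (Me3Si)2NH, THF, 65 °C, then evaporation; n-BuLi, THF, −78 °C; Tf2O, −78 °C to 0 °C
Reagents that add atoms: hexamethyldisilazane C[Si](C)(C)N[Si](C)(C)C; trifluoromethanesulfonic anhydride O=S(=O)(OS(=O)(=O)C(F)(F)F)C(F)(F)F
Why: O-silylation, then bromine–lithium exchange, triggers a 1,3-O-to-C silyl shift (retro-Brook rearrangement) to phenolate 10, which Tf2O traps, the standard sequence to ortho-silylaryl triflates.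

**Step 7**
Reactants: 5 hydroxy ester methyl (3S)-3-hydroxy-3-[4-methoxy-3-(3-methylbut-2-en-1-yl)phenyl]propanoate; 11 silylaryl triflate 3,5-bis(methoxymethoxy)-2-(trimethylsilyl)phenyl trifluoromethanesulfonate
Product: 14 protected flavanone (2S)-5,7-bis(methoxymethoxy)-2-[4-methoxy-3-(3-methylbut-2-en-1-yl)phenyl]-2,3-dihydro-4H-chromen-4-one, via 3,5-bis(methoxymethoxy)benzyne 12 (not isolated), via ortho-cesiated aryl ether 13 (not isolated)
Conditions: 11 (1.8 equiv), CsF (4 equiv), THF, 65 °C
Reagents that add atoms: none
Why: Proposed new method: fluoride attacks silicon of 11 and triflate leaves to give aryne 12, the fluoride-activated hydroxyl of 5 adds to the aryne carbon remote from the flanking OMOM group, and the resulting aryl anion 13 attacks the methyl ester and expels methoxide. The closest known reaction type is the fluoride-promoted annulation of arynes with methyl salicylates to xanthones (O–H addition to the aryne, then intramolecular acyl substitution), extended here from a phenol to an aliphatic benzylic alcohol. Ring C closes by a 6-exo-trig acyl substitution that completes the O1–C8a and C4–C4a bonds in the same operation. No stereocenter is formed: the C2–O bond of 5 is never broken, so the (S) configuration set in step 3 is carried into 14 unchanged. The step needs regioselective aryne capture, which the C5 oxygen secures because attack at the distal aryne carbon places the negative charge next to that inductively withdrawing substituent, where the acyl group must end. It also needs cyclisation to outrun protonation of 13, which the six-membered transition state, the weakly proton-donating THF and the excess of 11 (which also consumes the methoxide that could otherwise open ring C) should favour.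

**Step 8**
Reactants: 14 protected flavanone (2S)-5,7-bis(methoxymethoxy)-2-[4-methoxy-3-(3-methylbut-2-en-1-yl)phenyl]-2,3-dihydro-4H-chromen-4-one
Product: 15 target (2S)-5,7-dihydroxy-2-[4-methoxy-3-(3-methylbut-2-en-1-yl)phenyl]-2,3-dihydro-4H-chromen-4-one (4'-O-methyllicoflavanone)
Conditions: 3 M aq. HCl/MeOH, 45 °C
Reagents that add atoms: none
Why: Acid-catalysed acetal exchange with methanol removes both MOM ethers, while the aryl methyl ether, the prenyl alkene (no ortho phenol is available for chroman formation) and the C2 stereocentre should survive the mild acid.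

**Compound list**
1 | 1-(3-bromo-4-methoxyphenyl)ethan-1-one | CC(=O)c1ccc(OC)c(Br)c1 | starting material
2 | tributyl(3-methylbut-2-en-1-yl)stannane | CCCC[Sn](CCCC)(CCCC)CC=C(C)C | starting material
3 | 1-[4-methoxy-3-(3-methylbut-2-en-1-yl)phenyl]ethan-1-one | CC(=O)c1ccc(OC)c(CC=C(C)C)c1 | intermediate
4 | methyl 3-[4-methoxy-3-(3-methylbut-2-en-1-yl)phenyl]-3-oxopropanoate | COC(=O)CC(=O)c1ccc(OC)c(CC=C(C)C)c1 | intermediate
5 | methyl (3S)-3-hydroxy-3-[4-methoxy-3-(3-methylbut-2-en-1-yl)phenyl]propanoate | COC(=O)C[C@H](O)c1ccc(OC)c(CC=C(C)C)c1 | intermediate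
6 | benzene-1,3,5-triol (phloroglucinol) | Oc1cc(O)cc(O)c1 | starting material
7 | 3,5-bis(methoxymethoxy)phenol | COCOc1cc(O)cc(OCOC)c1 | intermediate
8 | 2-bromo-3,5-bis(methoxymethoxy)phenol | COCOc1cc(O)c(Br)c(OCOC)c1 | intermediate
9 | [2-bromo-3,5-bis(methoxymethoxy)phenoxy]trimethylsilane | COCOc1cc(O[Si](C)(C)C)c(Br)c(OCOC)c1 | intermediate (not isolated)
10 | lithium 3,5-bis(methoxymethoxy)-2-(trimethylsilyl)phenolate | [Li+].[O-]c1cc(OCOC)cc(OCOC)c1[Si](C)(C)C | intermediate (not isolated)
11 | 3,5-bis(methoxymethoxy)-2-(trimethylsilyl)phenyl trifluoromethanesulfonate | COCOc1cc(OS(=O)(=O)C(F)(F)F)c([Si](C)(C)C)c(OCOC)c1 | intermediate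
12 | 3,5-bis(methoxymethoxy)benzyne (1,2-didehydro-3,5-bis(methoxymethoxy)benzene) | COCOC1=CC(OCOC)=CC#C1 | intermediate (not isolated)
13 | cesium salt of the aryl anion methyl (3S)-3-[2-cesio-3,5-bis(methoxymethoxy)phenoxy]-3-[4-methoxy-3-(3-methylbut-2-en-1-yl)phenyl]propanoate | COC(=O)C[C@H](Oc1cc(OCOC)cc(OCOC)[c-]1)c1ccc(OC)c(CC=C(C)C)c1.[Cs+] | intermediate (not isolated)
14 | (2S)-5,7-bis(methoxymethoxy)-2-[4-methoxy-3-(3-methylbut-2-en-1-yl)phenyl]-2,3-dihydro-4H-chromen-4-one | COc1ccc([C@@H]2CC(=O)c3c(OCOC)cc(OCOC)cc3O2)cc1CC=C(C)C | intermediate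
15 | (2S)-5,7-dihydroxy-2-[4-methoxy-3-(3-methylbut-2-en-1-yl)phenyl]-2,3-dihydro-4H-chromen-4-one (4'-O-methyllicoflavanone) | COc1ccc([C@@H]2CC(=O)c3c(O)cc(O)cc3O2)cc1CC=C(C)C | target

Total step count: 8
Longest linear sequence: 5 steps (steps 4, 5, 6, 7, 8 from phloroglucinol; steps 1, 2, 3, 7, 8 are equally long)

**Steps most likely to fail**

1. Step 7 (key step, proposed new method). The aryl anion formed after O-arylation may be protonated, by the hydroxyl of a second molecule of 5 or by the ester α-CH2, before it cyclises. The alcohol may also be too weak a nucleophile to capture the aryne. In addition, the liberated methoxide may open ring C by E1cB (retro-oxa-Michael) ring opening and so erode the C2 configuration.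

   The fallback uses known chemistry and changes the approach: C4–C4a is made by aryllithium acylation and O1–C2 by Mitsunobu cyclisation with inversion, so the enantiomeric carbinol is needed. It sets out from keto ester 4 and bromophenol 8 and comes back to the route at 14. Keto ester 4 would be reduced with the enantiomeric catalyst RuCl(p-cymene)[(R,R)-TsDPEN] in HCO2H/Et3N to methyl (3R)-3-hydroxy-3-[4-methoxy-3-(3-methylbut-2-en-1-yl)phenyl]propanoate F1. Treatment with MeNHOMe·HCl and i-PrMgCl (THF, −20 °C) would give the Weinreb amide (3R)-3-hydroxy-N-methoxy-N-methyl-3-[4-methoxy-3-(3-methylbut-2-en-1-yl)phenyl]propanamide F2. Its magnesium alkoxide would be acylated by the dilithio species generated from bromophenol 8 with n-BuLi (2.2 equiv, THF, −78 °C), giving the hydroxy ketone (3R)-3-hydroxy-1-[2-hydroxy-4,6-bis(methoxymethoxy)phenyl]-3-[4-methoxy-3-(3-methylbut-2-en-1-yl)phenyl]propan-1-one F3. Intramolecular Mitsunobu etherification (PPh3, DIAD, THF, 0 °C) would then close the O1–C2 bond with inversion and deliver the (2S)-flavanone 14.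

2. Step 5. Bromination may also occur para to the hydroxyl, between the two MOM ethers, and the very electron-rich ring may be brominated twice.

   The fallback replaces electrophilic substitution by carbamate-directed ortho-metalation. It sets out from phenol 7 and comes back to the route at triflate 11. Phenol 7 would be carbamoylated with isopropyl isocyanate (Et3N cat., CH2Cl2) to 3,5-bis(methoxymethoxy)phenyl N-(propan-2-yl)carbamate F4. Transient N-silylation (TBSOTf, TMEDA), ortho-lithiation next to the carbamate (n-BuLi/TMEDA, Et2O, −78 °C) and a TMSCl quench would give 3,5-bis(methoxymethoxy)-2-(trimethylsilyl)phenyl N-(propan-2-yl)carbamate F5. The carbamate is the strongest directing group and acts together with the neighbouring MOM ether, so the site between them should be metalated. Cleavage of the carbamate with Et2NH/DBU in MeCN and triflation of the phenolate in the same flask with PhNTf2 would give 11.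

3. Step 1. The prenyl group may be transferred with allylic transposition, giving the 1,1-dimethylallyl isomer, or the double bond may migrate into conjugation with the ring through palladium hydride species.

   The fallback replaces the cross-coupling by an arylcopper alkylation. It sets out from bromo ketone 1 and comes back to the route at ketone 3. Ketone 1 would be protected with ethylene glycol (p-TsOH, toluene, Dean–Stark) as 2-(3-bromo-4-methoxyphenyl)-2-methyl-1,3-dioxolane F6. Bromine–lithium exchange (n-BuLi, THF, −78 °C), transmetalation with CuBr·SMe2 and alkylation with 1-bromo-3-methylbut-2-ene at its unsubstituted terminus would give 2-[4-methoxy-3-(3-methylbut-2-en-1-yl)phenyl]-2-methyl-1,3-dioxolane F7. Mild acid hydrolysis (PPTS, acetone/H2O) would return ketone 3.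

**Further compounds**
F1 | step 7 | methyl (3R)-3-hydroxy-3-[4-methoxy-3-(3-methylbut-2-en-1-yl)phenyl]propanoate | COC(=O)C[C@@H](O)c1ccc(OC)c(CC=C(C)C)c1
F2 | step 7 | (3R)-3-hydroxy-N-methoxy-N-methyl-3-[4-methoxy-3-(3-methylbut-2-en-1-yl)phenyl]propanamide | CON(C)C(=O)C[C@@H](O)c1ccc(OC)c(CC=C(C)C)c1
F3 | step 7 | (3R)-3-hydroxy-1-[2-hydroxy-4,6-bis(methoxymethoxy)phenyl]-3-[4-methoxy-3-(3-methylbut-2-en-1-yl)phenyl]propan-1-one | COCOc1cc(O)c(C(=O)C[C@@H](O)c2ccc(OC)c(CC=C(C)C)c2)c(OCOC)c1
F4 | step 5 | 3,5-bis(methoxymethoxy)phenyl N-(propan-2-yl)carbamate | CC(C)NC(=O)Oc1cc(OCOC)cc(OCOC)c1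
F5 | step 5 | 3,5-bis(methoxymethoxy)-2-(trimethylsilyl)phenyl N-(propan-2-yl)carbamate | CC(C)NC(=O)Oc1cc(OCOC)cc(OCOC)c1[Si](C)(C)C
F6 | step 1 | 2-(3-bromo-4-methoxyphenyl)-2-methyl-1,3-dioxolane | COc1ccc(C2(C)OCCO2)cc1Br
F7 | step 1 | 2-[4-methoxy-3-(3-methylbut-2-en-1-yl)phenyl]-2-methyl-1,3-dioxolane | COc1ccc(C2(C)OCCO2)cc1CC=C(C)C
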